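## Structural features

Gnetofuran A is a trans-2-aryl-3-(hydroxymethyl)-2,3-dihydrobenzofuran. Benzene ring B is fused through C3a and C7a to the five-membered ring O1–C2–C3; C2 carries ring A (4-hydroxy-3-methoxyphenyl), C3 carries CH2OH, C7 a methoxy group, and C5 an (E)-ethenyl bridge to ring C (3,5-dihydroxyphenyl). The only stereocentres, C2 (R) and C3 (S), are adjacent and trans. C3 is a benzylic CH between ring B, C2 and CH2OH and has no heteroatom of its own to direct its formation. The fragile parts are the three free phenols (oxidation), the E-stilbene (hydrogenation, light, strong acid) and the benzylic aryl ether O1–C2. That ether sits para to the ring-A oxygen, so it can open through a para-quinone methide under hot base and is cleaved by hydrogenolysis or strong Lewis acid. For this reason no deprotection by hydrogenation can come after the stilbene, or even after the C5 bromide, is in place. The real difficulty is the absolute configuration of C3 together with the trans relation to C2, while a C5 handle for the stilbene is carried through untouched. The key step uses the fact that C2 is bonded to O1 and to C1′ of ring A, whose para carbon bears oxygen. A cation at C2 is therefore delocalised onto that oxygen and is planar, and the ring-B phenol oxygen (future O1) can close onto it under the sole control of C3, so only C3 has to be made enantioselectively.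

## Logic of the disconnections

23 from 22: the three aryl O–Si bonds are cut last. Silyl ethers are chosen because fluoride removes them without touching the stilbene or the benzylic ether, and all three fall in one operation. The demand is that the medium stays buffered, so that the ring-A phenoxide cannot open the O1–C2 bond.

22 from 18 and 21: the C5–C(vinyl) bond is cut. This separates the achiral resorcinol styrene from the chiral core, and a Heck coupling sets the E geometry by its syn-insertion/syn-elimination course. The demand is a C5 bromide that has survived every earlier step, and silyl ethers that tolerate an amine base at moderate temperature.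

21 from 20 from 19: the terminal C=CH2 bond and two O–Si bonds are cut. This leads back to a commercial aldehyde in two routine steps; the forward methylenation must not expose the aryl silyl ethers to free alkoxide.

18 from 16 (key cut): the O1–C2 bond is opened. This removes the heterocycle and the C2 stereocentre from the problem, since the forward closure passes through a planar benzylic cation and is corrected thermodynamically to trans. The demands are a free ortho phenol on ring B, a donor oxygen para to the carbinol on ring A that survives acid, and conditions mild enough that C3 is not lost by elimination. The syn diol 16 must react with net retention at the carbinol carbon, which only the cationic pathway can deliver.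

16 from 15 from 14: the O-allyl bond of the ring-B phenol is restored and the CH2OH is taken back to the acyl–nitrogen bond of the auxiliary. Allyl is removable by Pd(0) at room temperature beside the bromide and the silyl ether. Reductive cleavage must be fast enough to outrun retro-aldol fragmentation of the doubly benzylic aldolate.

14 from 9 and 11: the bond between the α-carbon (future C3) and the carbinol carbon (future C2) is cut. This joins the two aryl halves and sets C3 through the auxiliary. Only the enolate face matters, because the carbinol configuration is erased later. The forward step needs a (Z)-enolate, a non-enolisable aldehyde, and no epimerisation of the acidic α-aryl centre.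

9 from 6 and 7, and 11 from 10: the N-acyl bond and one O–Si bond are cut. This gives a commercial auxiliary, a simple arylacetic acid and a commercial phenolic aldehyde. The acylation must avoid ketene formation from the arylacetyl unit.

6 from 4 from 2 from 1: the CH2–C(O) bond is cut (one-carbon homologation through the nitrile), then the O-allyl bond. This reaches a commercial salicylaldehyde that already carries bromine, methoxy and phenol in the right places. The homologation must avoid cyanide salts and must not touch the bromide or the allyl ether.

## Other disconnections considered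

Alternative 1: The cut is made at C3–CH2 and C2–aryl across the C2=C3 bond of a benzofuran. In the forward step, benzofuran A1 would be metalated at C2 and combined with aryl boronic ester A2 to give a boronate. A chiral π-allylpalladium electrophile would then attack C3 while the aryl group migrates from boron to C2, giving A3 with aryl and allyl trans. In its favour, two C–C bonds and both stereocentres arise in one catalytic, enantioselective step from flat, easily made partners. On that point (stereocentres per step, no stoichiometric auxiliary to attach and cleave) it is better than the chosen plan. Against it here: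
- The C3 substituent arrives as allyl and must be cut back by two carbons (alkene isomerisation, oxidative cleavage, reduction), passing through an epimerisable α-aryl aldehyde.
- The tertiary benzylic C2–B bond must be replaced by hydrogen with clean retention.
- The C5 acetal must still be unveiled and olefinated, with an E/Z question the Heck route does not have.
- Enantiocontrol on a 7-methoxybenzofuran with an electron-rich migrating aryl would have to be assumed rather than known.

Structurally the two plans reach the same core. Mechanistically the chosen plan uses a substrate-controlled, self-correcting closure, whereas this one depends wholly on catalyst control. In step count the endgame here would be roughly six or seven operations against two, so the chosen plan should be shorter overall.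

Alternative 2: The cut removes ring B altogether, at C3a–C7a and C4–C5. In the forward step, pyrone A4, which carries the alkyne on a three-atom tether from the C3 oxygen, would undergo an intramolecular [4+2] addition across C3 and C6 on heating. Loss of carbon dioxide from the bridged lactone would then give A5, the fully silylated target. In its favour, the benzene ring and the dihydrofuran form together, the substitution pattern of ring B is fixed by the tether whatever the usual rules of aromatic substitution say, no metal is needed, and A5 is one deprotection from the target. The endgame is therefore better than that of the chosen plan, and the regiochemical certainty is at least equal. Against it: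
- The reaction creates no stereocentre. Both C2 and C3 must already be present in A4 as an acyclic benzylic/propargylic ether.
- Making that ether requires a stereodefined etherification of an electron-rich benzylic carbinol with a hydroxypyrone, where SN1 scrambling threatens.
- The temperatures typical of pyrone–alkyne cycloadditions endanger the styryl unit, which can itself act as a 2π or 4π partner, and the benzylic ether next to a para-silyloxyaryl group.
- The 3-hydroxy-4-methoxy-6-styrylpyrone is a multistep target of its own.

The mechanism is robust and irreversible, but the stereochemical problem is only moved, not solved. Overall step economy should be worse than in the chosen plan.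

Alternative 3: The cut is made at C2–C3 and O1–C2. In the forward step, the ylide from chiral benzyl sulfonium salt A7 would add to the methide carbon of o-quinone methide A6, generated in the flask. The phenoxide would then displace the sulfide at C2 to give A8, trans by way of the anti betaine. In its favour, this is the most convergent of all: both aryl halves are joined, and the ring, two bonds and both stereocentres form in one operation, without an auxiliary. A8 is the same kind of C5 bromide as 18, so the endgame is equal, and in steps to the core it is better than the chosen plan. Against it here: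
- A6 carries a CH2OSi group on the methide carbon and can tautomerise to a vinylphenol instead of being trapped.
- The electron-rich, semi-stabilised ylide adds less reversibly, and its sulfonium salt ionises easily, so the level and even the sense of asymmetric induction from the sulfide cannot be predicted.
- A low enantiomeric ratio could not be upgraded by separating diastereomers, as it can at 14.
- The benzyl ether of A8 would have to be removed beside a stilbene.

Structurally and in the endgame the two plans are equivalent. Mechanistically the chosen plan offers predictable absolute control and a self-correcting ring closure, at the price of roughly four more steps.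

Key step: step 9

Remark on protecting groups: the ring-A phenol is carried as a triisopropylsilyl ether, not a benzyl ether. A benzyl ether could be removed at the end only by hydrogenolysis or strong Lewis acid, which the stilbene, the aryl bromide and the O1–C2 bond would not survive. The skeletons of 16 and 18 and the bond formed in the key step are unchanged.

Remark on configuration: the descriptors were checked. The (R)-auxiliary in an Evans syn aldol gives (2R,3R)-14, reduction gives (1R,2S)-15 and 16 (the C2 descriptor changes only through CIP priorities), and closure with net retention at the carbinol carbon gives (2R,3S)-18, the trans series of the target.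

## Route

Step 1
Reactants: 1 5-bromo-2-hydroxy-3-methoxybenzaldehyde
Product: 2 2-(allyloxy)-5-bromo-3-methoxybenzaldehyde
Conditions: allyl bromide, K2CO3, DMF, rt to 50 °C
Reagents that add atoms: allyl bromide, C=CCBr
Why: Williamson etherification of the acidic salicylaldehyde phenol. Allyl is chosen because it survives base, borane and hydride chemistry and is later removed by Pd(0) at room temperature without touching the aryl bromide or a silyl ether.

Step 2
Reactants: 2 2-(allyloxy)-5-bromo-3-methoxybenzaldehyde
Product: 4 2-[2-(allyloxy)-5-bromo-3-methoxyphenyl]acetonitrile, via N-(1-tosylvinyl)formamide 3 (not isolated)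
Conditions: TosMIC, t-BuOK, DME, −50 °C; then MeOH, reflux
Reagents that add atoms: tosylmethyl isocyanide (TosMIC), Cc1ccc(cc1)S(=O)(=O)C[N+]#[C-]
Why: Van Leusen reductive cyanation. The TosMIC anion adds to the aldehyde, the oxazoline opens to 3, and methanolysis of the formyl group with loss of sulfinate gives the homologous nitrile, so one carbon is added without cyanide salts; the bromide and allyl ether are inert to cold alkoxide.

Step 3
Reactants: 4 2-[2-(allyloxy)-5-bromo-3-methoxyphenyl]acetonitrile
Product: 6 2-[2-(allyloxy)-5-bromo-3-methoxyphenyl]acetic acid, via primary amide 5 (not isolated)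
Conditions: NaOH, EtOH/H2O, reflux; then aq. HCl to pH 2
Reagents that add atoms: water, O (delivered as aqueous NaOH)
Why: Base hydrolysis of an arylacetonitrile through the amide to the carboxylate; aryl bromide, aryl allyl ether and methyl ether are stable to aqueous hydroxide.

Step 4
Reactants: 6 2-[2-(allyloxy)-5-bromo-3-methoxyphenyl]acetic acid; 7 (R)-4-benzyl-2-oxazolidinone
Product: 9 (R)-3-{2-[2-(allyloxy)-5-bromo-3-methoxyphenyl]acetyl}-4-benzyloxazolidin-2-one, via mixed pivalic anhydride 8 (not isolated)
Conditions: PivCl, Et3N, THF, −20 °C; then 7, LiCl, −20 °C to rt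
Reagents that add atoms: pivaloyl chloride, CC(C)(C)C(=O)Cl (its acyl group stays only in intermediate 8)
Why: N-acylation of the oxazolidinone through the mixed anhydride with LiCl activation. This avoids butyllithium, and the low temperature suppresses ketene formation from the arylacetyl unit; attack occurs at the less hindered arylacetyl carbonyl of 8.

Step 5
Reactants: 10 vanillin
Product: 11 3-methoxy-4-(triisopropylsilyloxy)benzaldehyde
Conditions: TIPSCl, imidazole, DMF, rt
Reagents that add atoms: chlorotriisopropylsilane, CC(C)[Si](Cl)(C(C)C)C(C)C
Why: Standard silylation of a phenol. The bulky aryl silyl ether tolerates the boron aldol, borohydride, Pd(0)/amine and catalytic sulfonic acid, keeps a donor oxygen para to the future carbinol, and falls to fluoride at the end.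

Step 6
Reactants: 9 (R)-3-{2-[2-(allyloxy)-5-bromo-3-methoxyphenyl]acetyl}-4-benzyloxazolidin-2-one; 11 3-methoxy-4-(triisopropylsilyloxy)benzaldehyde
Product: 14 (R)-4-benzyl-3-{(2R,3R)-2-[2-(allyloxy)-5-bromo-3-methoxyphenyl]-3-hydroxy-3-[3-methoxy-4-(triisopropylsilyloxy)phenyl]propanoyl}oxazolidin-2-one, via (Z)-dibutylboron enolate 12 (not isolated), via dibutylboron aldolate 13 (not isolated)
Conditions: Bu2BOTf, i-Pr2NEt, CH2Cl2, 0 °C; then 11, −78 to 0 °C; then pH 7 buffer, MeOH, 30% H2O2, 0 °C
Reagents that add atoms: dibutylboron triflate, CCCCB(CCCC)OS(=O)(=O)C(F)(F)F (the Bu2B group stays only in intermediates 12 and 13)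
Why: Evans syn aldol. Soft enolisation gives the (Z)-boron enolate 12, which adds to the non-enolisable aldehyde through a closed Zimmerman–Traxler chair with the imide dipoles opposed; the benzyl group of the (R)-auxiliary blocks one enolate face and so fixes the α-carbon as R (the future C3), and the chair makes the carbinol syn (3R). Chromatography at this stage should remove any diastereomer that differs at the α-carbon, which is the only one that matters later.

Step 7
Reactants: 14 (R)-4-benzyl-3-{(2R,3R)-2-[2-(allyloxy)-5-bromo-3-methoxyphenyl]-3-hydroxy-3-[3-methoxy-4-(triisopropylsilyloxy)phenyl]propanoyl}oxazolidin-2-one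
Product: 15 (1R,2S)-2-[2-(allyloxy)-5-bromo-3-methoxyphenyl]-1-[3-methoxy-4-(triisopropylsilyloxy)phenyl]propane-1,3-diol
Conditions: LiBH4, MeOH (1 equiv), THF, 0 °C
Reagents that add atoms: none
Why: Reductive cleavage of the N-acyl oxazolidinone to the primary alcohol with recovery of the auxiliary. Hydride attacks the exocyclic carbonyl quickly at 0 °C, which should outrun retro-aldol cleavage and leave the α-centre untouched; its descriptor becomes S only because the CIP priorities change.

Step 8
Reactants: 15 (1R,2S)-2-[2-(allyloxy)-5-bromo-3-methoxyphenyl]-1-[3-methoxy-4-(triisopropylsilyloxy)phenyl]propane-1,3-diol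
Product: 16 (1R,2S)-2-(5-bromo-2-hydroxy-3-methoxyphenyl)-1-[3-methoxy-4-(triisopropylsilyloxy)phenyl]propane-1,3-diol
Conditions: Pd(PPh3)4 (cat.), morpholine, THF, rt
Reagents that add atoms: none
Why: Tsuji–Trost deallylation. Pd(0) ionises the aryl allyl ether to a π-allyl complex that morpholine captures; at room temperature this is much faster than oxidative addition into the electron-rich aryl bromide, and the neutral amine leaves the aryl silyl ether intact.

Step 9
Reactants: 16 (1R,2S)-2-(5-bromo-2-hydroxy-3-methoxyphenyl)-1-[3-methoxy-4-(triisopropylsilyloxy)phenyl]propane-1,3-diol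
Product: 18 [(2R,3S)-5-bromo-7-methoxy-2-[3-methoxy-4-(triisopropylsilyloxy)phenyl]-2,3-dihydro-1-benzofuran-3-yl]methanol, via benzylic cation 17 (not isolated)
Conditions: TsOH·H2O (10 mol %), CH2Cl2/HFIP 9:1, 0.02 M, 0 °C to rt
Reagents that add atoms: none
Why: Protonation of the benzylic hydroxyl of 16 and loss of water give cation 17, whose charge is delocalised through ring A onto the para silyloxy oxygen (a quinone-methide-like oxocarbenium), so C2 becomes planar and the carbinol configuration is erased. The ortho phenol oxygen of ring B then adds to this carbon in a 5-exo-trig closure that forms O1–C2 and the dihydrofuran ring; the closest known reaction type is the acid-mediated cyclisation of 1,2-diarylpropane-1,3-diols bearing an ortho phenol to trans-2-aryl-3-(hydroxymethyl)-2,3-dihydrobenzofurans. The new stereocentre C2 is controlled by the existing C3 centre, because closure goes through the rotamer about C2–C3 that keeps ring A away from the CH2OH group, which places the aryl group trans to CH2OH. Since the benzylic aryl ether of 18 can re-ionise under the same acid, any cis isomer should return to 17 and drain into the more stable trans isomer, so kinetic and thermodynamic control point the same way. For the syn diol 16 this amounts to net retention at the carbinol carbon, which a direct SN2 displacement could not give, and the C1 epimer would converge through the same cation. Chemoselectivity is needed against the primary hydroxyl, which could only close a strained oxetane (4-exo) and is therefore not competitive, and against intermolecular capture, which dilution suppresses. C3 must keep its configuration: it is not part of the cation, and catalytic acid at low temperature is chosen so that E1 loss of the C3 proton to a stilbene, the one pathway that could erase it, does not set in. The silyloxy group is a weaker donor than an alkoxy group, which is why the ionising co-solvent hexafluoroisopropanol is added, while an aryl triisopropylsilyl ether should tolerate catalytic TsOH.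

Step 10
Reactants: 19 3,5-dihydroxybenzaldehyde
Product: 20 3,5-bis(tert-butyldimethylsilyloxy)benzaldehyde
Conditions: TBSCl, imidazole, DMF, rt
Reagents that add atoms: tert-butyldimethylsilyl chloride, CC(C)(C)[Si](C)(C)Cl
Why: Standard double silylation of the phenols, so that all three protecting groups of the final intermediate can be removed by fluoride in one operation.

Step 11
Reactants: 20 3,5-bis(tert-butyldimethylsilyloxy)benzaldehyde
Product: 21 3,5-bis(tert-butyldimethylsilyloxy)styrene
Conditions: Ph3PCH3Br, t-BuOK, THF, 0 °C to rt (ylide preformed, slight excess of salt)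
Reagents that add atoms: methyltriphenylphosphonium bromide, C[P+](c1ccccc1)(c1ccccc1)c1ccccc1.[Br-]
Why: Wittig methylenation of an aromatic aldehyde with the non-stabilised ylide; preforming the ylide with a slight excess of the salt leaves no free alkoxide to attack the aryl silyl ethers.

Step 12
Reactants: 18 [(2R,3S)-5-bromo-7-methoxy-2-[3-methoxy-4-(triisopropylsilyloxy)phenyl]-2,3-dihydro-1-benzofuran-3-yl]methanol; 21 3,5-bis(tert-butyldimethylsilyloxy)styrene
Product: 22 [(2R,3S)-5-{(E)-2-[3,5-bis(tert-butyldimethylsilyloxy)phenyl]ethenyl}-7-methoxy-2-[3-methoxy-4-(triisopropylsilyloxy)phenyl]-2,3-dihydro-1-benzofuran-3-yl]methanol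
Conditions: Pd2(dba)3 (cat.), P(t-Bu)3·HBF4, Cy2NMe, dioxane, 60 °C
Reagents that add atoms: none
Why: Mizoroki–Heck coupling. The electron-rich trialkylphosphine allows oxidative addition into the unhindered but electron-rich C5 bromide at moderate temperature; aryl migration to the terminal styrene carbon and syn β-hydride elimination give the E-stilbene, and the amine base spares the silyl ethers, the free primary alcohol and both stereocentres.

Step 13
Reactants: 22 [(2R,3S)-5-{(E)-2-[3,5-bis(tert-butyldimethylsilyloxy)phenyl]ethenyl}-7-methoxy-2-[3-methoxy-4-(triisopropylsilyloxy)phenyl]-2,3-dihydro-1-benzofuran-3-yl]methanol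
Product: 23 gnetofuran A, 5-{(E)-2-[(2R,3S)-2-(4-hydroxy-3-methoxyphenyl)-3-(hydroxymethyl)-7-methoxy-2,3-dihydro-1-benzofuran-5-yl]ethenyl}benzene-1,3-diol
Conditions: TBAF, AcOH (1:1), THF, 0 °C to rt, exclusion of light and air
Reagents that add atoms: none
Why: Fluoride-induced cleavage of the three aryl silyl ethers. The acetic acid buffer keeps the ring-A phenol protonated so that the O1–C2 bond cannot open through a para-quinone methide, and neither stereocentre nor the E-alkene is touched.

## Compound list

1 | 5-bromo-2-hydroxy-3-methoxybenzaldehyde | COc1cc(Br)cc(C=O)c1O | starting material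
2 | 2-(allyloxy)-5-bromo-3-methoxybenzaldehyde | COc1cc(Br)cc(C=O)c1OCC=C | intermediate
3 | N-{2-[2-(allyloxy)-5-bromo-3-methoxyphenyl]-1-tosylethenyl}formamide (alkene geometry not defined; not isolated) | COc1cc(Br)cc(C=C(NC=O)S(=O)(=O)c2ccc(C)cc2)c1OCC=C | intermediate
4 | 2-[2-(allyloxy)-5-bromo-3-methoxyphenyl]acetonitrile | COc1cc(Br)cc(CC#N)c1OCC=C | intermediate
5 | 2-[2-(allyloxy)-5-bromo-3-methoxyphenyl]acetamide (not isolated) | COc1cc(Br)cc(CC(N)=O)c1OCC=C | intermediate
6 | 2-[2-(allyloxy)-5-bromo-3-methoxyphenyl]acetic acid | COc1cc(Br)cc(CC(=O)O)c1OCC=C | intermediate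
7 | (R)-4-benzyl-2-oxazolidinone | O=C1N[C@H](Cc2ccccc2)CO1 | starting material
8 | 2-[2-(allyloxy)-5-bromo-3-methoxyphenyl]acetic pivalic anhydride (not isolated) | COc1cc(Br)cc(CC(=O)OC(=O)C(C)(C)C)c1OCC=C | intermediate
9 | (R)-3-{2-[2-(allyloxy)-5-bromo-3-methoxyphenyl]acetyl}-4-benzyloxazolidin-2-one | COc1cc(Br)cc(CC(=O)N2[C@H](Cc3ccccc3)COC2=O)c1OCC=C | intermediate
10 | vanillin (4-hydroxy-3-methoxybenzaldehyde) | COc1cc(C=O)ccc1O | starting material
11 | 3-methoxy-4-(triisopropylsilyloxy)benzaldehyde | COc1cc(C=O)ccc1O[Si](C(C)C)(C(C)C)C(C)C | intermediate
12 | (Z)-O-dibutylboryl enolate of 9 (not isolated) | COc1cc(Br)cc(/C=C(\OB(CCCC)CCCC)N2[C@H](Cc3ccccc3)COC2=O)c1OCC=C | intermediate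
13 | O-dibutylboryl aldolate of 14, (2R,3R) (not isolated) | C=CCOc1c(OC)cc(Br)cc1[C@H]([C@@H](OB(CCCC)CCCC)c1ccc(O[Si](C(C)C)(C(C)C)C(C)C)c(OC)c1)C(=O)N1[C@H](Cc2ccccc2)COC1=O | intermediate
14 | (R)-4-benzyl-3-{(2R,3R)-2-[2-(allyloxy)-5-bromo-3-methoxyphenyl]-3-hydroxy-3-[3-methoxy-4-(triisopropylsilyloxy)phenyl]propanoyl}oxazolidin-2-one | C=CCOc1c(OC)cc(Br)cc1[C@H]([C@@H](O)c1ccc(O[Si](C(C)C)(C(C)C)C(C)C)c(OC)c1)C(=O)N1[C@H](Cc2ccccc2)COC1=O | intermediate
15 | (1R,2S)-2-[2-(allyloxy)-5-bromo-3-methoxyphenyl]-1-[3-methoxy-4-(triisopropylsilyloxy)phenyl]propane-1,3-diol | C=CCOc1c(OC)cc(Br)cc1[C@H]([C@@H](O)c1ccc(O[Si](C(C)C)(C(C)C)C(C)C)c(OC)c1)CO | intermediate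
16 | (1R,2S)-2-(5-bromo-2-hydroxy-3-methoxyphenyl)-1-[3-methoxy-4-(triisopropylsilyloxy)phenyl]propane-1,3-diol | Oc1c(OC)cc(Br)cc1[C@H]([C@@H](O)c1ccc(O[Si](C(C)C)(C(C)C)C(C)C)c(OC)c1)CO | intermediate
17 | C1 benzylic cation of 16, (2S), stabilised by the para silyloxy group (not isolated) | Oc1c(OC)cc(Br)cc1[C@H]([CH+]c1ccc(O[Si](C(C)C)(C(C)C)C(C)C)c(OC)c1)CO | intermediate
18 | [(2R,3S)-5-bromo-7-methoxy-2-[3-methoxy-4-(triisopropylsilyloxy)phenyl]-2,3-dihydro-1-benzofuran-3-yl]methanol | COc1cc([C@@H]2Oc3c(OC)cc(Br)cc3[C@H]2CO)ccc1O[Si](C(C)C)(C(C)C)C(C)C | intermediate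
19 | 3,5-dihydroxybenzaldehyde | O=Cc1cc(O)cc(O)c1 | starting material
20 | 3,5-bis(tert-butyldimethylsilyloxy)benzaldehyde | O=Cc1cc(O[Si](C)(C)C(C)(C)C)cc(O[Si](C)(C)C(C)(C)C)c1 | intermediate
21 | 3,5-bis(tert-butyldimethylsilyloxy)styrene | C=Cc1cc(O[Si](C)(C)C(C)(C)C)cc(O[Si](C)(C)C(C)(C)C)c1 | intermediate
22 | [(2R,3S)-5-{(E)-2-[3,5-bis(tert-butyldimethylsilyloxy)phenyl]ethenyl}-7-methoxy-2-[3-methoxy-4-(triisopropylsilyloxy)phenyl]-2,3-dihydro-1-benzofuran-3-yl]methanol | COc1cc([C@@H]2Oc3c(OC)cc(/C=C/c4cc(O[Si](C)(C)C(C)(C)C)cc(O[Si](C)(C)C(C)(C)C)c4)cc3[C@H]2CO)ccc1O[Si](C(C)C)(C(C)C)C(C)C | intermediate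
23 | gnetofuran A, 5-{(E)-2-[(2R,3S)-2-(4-hydroxy-3-methoxyphenyl)-3-(hydroxymethyl)-7-methoxy-2,3-dihydro-1-benzofuran-5-yl]ethenyl}benzene-1,3-diol | COc1cc([C@@H]2Oc3c(OC)cc(/C=C/c4cc(O)cc(O)c4)cc3[C@H]2CO)ccc1O | target

Total step count: 13. Longest linear sequence: 10 steps (steps 1, 2, 3, 4, 6, 7, 8, 9, 12, 13); steps 5, 10 and 11 are side branches.

## Least certain steps

Step 9 (key step). The most likely failures are E1 loss of the C3 proton from the cation, premature loss of the silyl group, and intermolecular etherification. The silyloxy-stabilised cation forms less readily than an alkoxy-stabilised one and may call for more forcing acid, and stilbene formation followed by reprotonation would erode the C3 configuration. The fallback sets out from 16 and comes back at 18; it replaces the cation by a neutral quinone methide. Buffered fluoride (TBAF/AcOH, THF, 0 °C) should give (1R,2S)-2-(5-bromo-2-hydroxy-3-methoxyphenyl)-1-(4-hydroxy-3-methoxyphenyl)propane-1,3-diol F1. With the para phenol free, a weak acid (PPTS, CH2Cl2, rt) should suffice to dehydrate it to the para-quinone methide 4-[(2S)-2-(5-bromo-2-hydroxy-3-methoxyphenyl)-3-hydroxypropylidene]-2-methoxycyclohexa-2,5-dien-1-one F2. The ring-B phenol should trap this in the flask by reversible intramolecular oxa-Michael addition, giving the trans phenol 4-[(2R,3S)-5-bromo-3-(hydroxymethyl)-7-methoxy-2,3-dihydro-1-benzofuran-2-yl]-2-methoxyphenol F3. Phenol-selective silylation through the phenoxide (TIPSCl, DBU, CH2Cl2, 0 °C) should then return 18.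

Step 6. The likely failures are incomplete addition and retro-aldol cleavage, because the electron-rich aldehyde is a weak electrophile and the adduct a doubly benzylic aldolate. Leakage of enolate facial selectivity or epimerisation of the acidic α-aryl centre would lower the enantiomeric purity of everything downstream. The fallback sets out from 6 and comes back at 15; it changes the auxiliary and the enolate to a more nucleophilic chlorotitanium system whose adduct is cleaved by a milder hydride. Coupling of 6 with commercial (R)-4-benzyl-1,3-thiazolidine-2-thione (EDC·HCl, DMAP, CH2Cl2) should give (R)-3-{2-[2-(allyloxy)-5-bromo-3-methoxyphenyl]acetyl}-4-benzyl-1,3-thiazolidine-2-thione F4. Its titanium enolate (TiCl4, i-Pr2NEt, N-methylpyrrolidinone, CH2Cl2, −78 to 0 °C), in the non-chelated mode that has the same facial sense as the boron aldol, should add to 11 to give (2R,3R)-2-[2-(allyloxy)-5-bromo-3-methoxyphenyl]-1-[(R)-4-benzyl-2-thioxo-1,3-thiazolidin-3-yl]-3-hydroxy-3-[3-methoxy-4-(triisopropylsilyloxy)phenyl]propan-1-one F5. Reduction with NaBH4 (THF/EtOH, 0 °C) should then give 15 directly.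

Step 2. The likely failure is diversion of the TosMIC adduct to an oxazoline or oxazole without the reductive ring opening, or incomplete deformylation; both are sensitive to temperature and substitution with aromatic aldehydes. The fallback sets out from 2 and comes back at 6; it homologates through an enol ether and does not pass through the nitrile 4. Wittig reaction with (methoxymethyl)triphenylphosphonium chloride and t-BuOK (THF, 0 °C) should give 2-(allyloxy)-5-bromo-1-methoxy-3-(2-methoxyethenyl)benzene F6 as an E/Z mixture. Mild acid hydrolysis (aq. HCl, THF, rt) should give 2-[2-(allyloxy)-5-bromo-3-methoxyphenyl]acetaldehyde F7, and Pinnick oxidation (NaClO2, NaH2PO4, 2-methyl-2-butene, t-BuOH/H2O) should give 6.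

Step 12. The likely failure is slow oxidative addition into the electron-rich bromide, which would let styrene oligomerisation and gradual loss of silyl groups under warm amine base take over. The fallback sets out from 21 (and uses 18) and comes back at 22; it replaces the Heck coupling by a Suzuki–Miyaura coupling in which the E geometry is fixed beforehand. Cross-metathesis of 21 with commercial vinylboronic acid pinacol ester (second-generation ruthenium carbene catalyst, CH2Cl2, 40 °C) should give (E)-2-{2-[3,5-bis(tert-butyldimethylsilyloxy)phenyl]ethenyl}-4,4,5,5-tetramethyl-1,3,2-dioxaborolane F8. Coupling of this with 18 (Pd(dppf)Cl2, K3PO4, dioxane/H2O, 60 °C) should give 22; any partial desilylation there would be harmless, because step 13 removes all silyl groups.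

## Further compounds

F1 | step 9 | (1R,2S)-2-(5-bromo-2-hydroxy-3-methoxyphenyl)-1-(4-hydroxy-3-methoxyphenyl)propane-1,3-diol | Oc1c(OC)cc(Br)cc1[C@H]([C@@H](O)c1ccc(O)c(OC)c1)CO
F2 | step 9 | 4-[(2S)-2-(5-bromo-2-hydroxy-3-methoxyphenyl)-3-hydroxypropylidene]-2-methoxycyclohexa-2,5-dien-1-one (para-quinone methide, formed in the flask) | Oc1c(OC)cc(Br)cc1[C@H](C=C1C=CC(=O)C(OC)=C1)CO
F3 | step 9 | 4-[(2R,3S)-5-bromo-3-(hydroxymethyl)-7-methoxy-2,3-dihydro-1-benzofuran-2-yl]-2-methoxyphenol | COc1cc([C@@H]2Oc3c(OC)cc(Br)cc3[C@H]2CO)ccc1O
F4 | step 6 | (R)-3-{2-[2-(allyloxy)-5-bromo-3-methoxyphenyl]acetyl}-4-benzyl-1,3-thiazolidine-2-thione | COc1cc(Br)cc(CC(=O)N2[C@H](Cc3ccccc3)CSC2=S)c1OCC=C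
F5 | step 6 | (2R,3R)-2-[2-(allyloxy)-5-bromo-3-methoxyphenyl]-1-[(R)-4-benzyl-2-thioxo-1,3-thiazolidin-3-yl]-3-hydroxy-3-[3-methoxy-4-(triisopropylsilyloxy)phenyl]propan-1-one | C=CCOc1c(OC)cc(Br)cc1[C@H]([C@@H](O)c1ccc(O[Si](C(C)C)(C(C)C)C(C)C)c(OC)c1)C(=O)N1[C@H](Cc2ccccc2)CSC1=S
F6 | step 2 | 2-(allyloxy)-5-bromo-1-methoxy-3-(2-methoxyethenyl)benzene (E/Z mixture) | COC=Cc1cc(Br)cc(OC)c1OCC=C
F7 | step 2 | 2-[2-(allyloxy)-5-bromo-3-methoxyphenyl]acetaldehyde | COc1cc(Br)cc(CC=O)c1OCC=C
F8 | step 12 | (E)-2-{2-[3,5-bis(tert-butyldimethylsilyloxy)phenyl]ethenyl}-4,4,5,5-tetramethyl-1,3,2-dioxaborolane | CC1(C)OB(/C=C/c2cc(O[Si](C)(C)C(C)(C)C)cc(O[Si](C)(C)C(C)(C)C)c2)OC1(C)C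
A1 | alternative 1 | 5-(1,3-dioxolan-2-yl)-7-methoxy-1-benzofuran | COc1cc(C2OCCO2)cc2ccoc12
A2 | alternative 1 | tert-butyl[2-methoxy-4-(4,4,5,5-tetramethyl-1,3,2-dioxaborolan-2-yl)phenoxy]dimethylsilane | COc1cc(B2OC(C)(C)C(C)(C)O2)ccc1O[Si](C)(C)C(C)(C)C
A3 | alternative 1 | trans-3-allyl-2-[4-(tert-butyldimethylsilyloxy)-3-methoxyphenyl]-5-(1,3-dioxolan-2-yl)-7-methoxy-2-(4,4,5,5-tetramethyl-1,3,2-dioxaborolan-2-yl)-2,3-dihydro-1-benzofuran (aryl trans to allyl) | COc1cc([C@]2(B3OC(C)(C)C(C)(C)O3)Oc3c(OC)cc(C4OCCO4)cc3[C@H]2CC=C)ccc1O[Si](C)(C)C(C)(C)C
A4 | alternative 2 | 3-{1-[4-(tert-butyldimethylsilyloxy)-3-methoxyphenyl]-2-[(tert-butyldimethylsilyloxy)methyl]but-3-yn-1-yloxy}-6-{(E)-2-[3,5-bis(tert-butyldimethylsilyloxy)phenyl]ethenyl}-4-methoxy-2H-pyran-2-one, configured as in A5 | COc1cc([C@@H]([C@H](CO[Si](C)(C)C(C)(C)C)C#C)Oc2c(OC)cc(/C=C/c3cc(O[Si](C)(C)C(C)(C)C)cc(O[Si](C)(C)C(C)(C)C)c3)oc2=O)ccc1O[Si](C)(C)C(C)(C)C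
A5 | alternative 2 | tetrakis(tert-butyldimethylsilyl) gnetofuran A | COc1cc([C@@H]2Oc3c(OC)cc(/C=C/c4cc(O[Si](C)(C)C(C)(C)C)cc(O[Si](C)(C)C(C)(C)C)c4)cc3[C@H]2CO[Si](C)(C)C(C)(C)C)ccc1O[Si](C)(C)C(C)(C)C
A6 | alternative 3 | 4-bromo-6-[2-(tert-butyldimethylsilyloxy)ethylidene]-2-methoxycyclohexa-2,4-dien-1-one (o-quinone methide) | COC1=CC(Br)=CC(=CCO[Si](C)(C)C(C)(C)C)C1=O
A7 | alternative 3 | (2R,5R)-1-[4-(benzyloxy)-3-methoxybenzyl]-2,5-dimethylthiolan-1-ium tetrafluoroborate | C[C@@H]1CC[C@@H](C)[S+]1Cc1ccc(OCc2ccccc2)c(OC)c1.F[B-](F)(F)F
A8 | alternative 3 | trans-2-(4-benzyloxy-3-methoxyphenyl)-5-bromo-3-[(tert-butyldimethylsilyloxy)methyl]-7-methoxy-2,3-dihydro-1-benzofuran, (2R,3S) | COc1cc([C@@H]2Oc3c(OC)cc(Br)cc3[C@H]2CO[Si](C)(C)C(C)(C)C)ccc1OCc1ccccc1
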